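**Strategy**

Everything rests on cutting ring C of the flavanone at O1–C2 and C3–C4. These two bonds flank the C2–C3 ethylene unit that carries ring B, so ring C maps onto a four-atom oxa-diene (ring A oxygen, C8a, C4a, C4: a ring A ortho-quinone methide) and a ring B vinyl arene. In one operation a chiral phosphoric acid and trimethyl orthoformate turn a bis-silylated phloroglucinaldehyde into a 4-methoxy quinone methide that adds the styrene, closing ring C, setting C2 as S and delivering C4 already oxygenated. The styrene is a silyl-protected 6-vinyl-8-prenylchromene; hydrolysis, oxidation and desilylation then give the target.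

Key step: step 6

Assumption: the sense of induction of the phosphoric acid cannot be predicted safely; the route is written with the catalyst enantiomer that delivers the 2S series, to be fixed in a first trial.
Assumption: 5-bromo-2,4-dihydroxybenzaldehyde is taken as a purchasable starting material.

**Route**

Step 1
Reactants: 1 2,4,6-trihydroxybenzaldehyde
Product: 2 2-hydroxy-4,6-bis(tert-butyldimethylsilyloxy)benzaldehyde
Conditions: TBSCl (2.1 equiv), imidazole (4 equiv), DMF, 0 °C to rt
Reagents that add atoms: tert-butyldimethylsilyl chloride CC(C)(C)[Si](C)(C)Cl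
Why: Imidazole-mediated phenol silylation: the para hydroxyl and one of the two equivalent ortho hydroxyls react, while the last ortho hydroxyl, locked in a hydrogen bond to the formyl oxygen and now crowded, should stay free as the quinone methide requires.

Step 2
Reactants: 3 5-bromo-2,4-dihydroxybenzaldehyde; 4 3-methylbut-2-enal
Product: 6 8-bromo-5-hydroxy-2,2-dimethyl-2H-chromene-6-carbaldehyde, via ortho-quinone methide 5 (not isolated)
Conditions: EDDA (ethylenediammonium diacetate, 20 mol %), xylene, 130 °C
Reagents that add atoms: none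
Why: Chromene annulation of a resorcinol with an enal (Knoevenagel-type condensation to 5, then oxa-6π electrocyclisation): bromine blocks C5, so only the carbon between the two hydroxyls can react, and the free 4-hydroxyl rather than the chelated 2-hydroxyl supplies the pyran oxygen, which leaves bromine at the later prenyl position.

Step 3
Reactants: 6 8-bromo-5-hydroxy-2,2-dimethyl-2H-chromene-6-carbaldehyde
Product: 7 8-bromo-5-(tert-butyldimethylsilyloxy)-2,2-dimethyl-2H-chromene-6-carbaldehyde
Conditions: TBSOTf (1.3 equiv), 2,6-lutidine (2 equiv), CH2Cl2, 0 °C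
Reagents that add atoms: tert-butyldimethylsilyl triflate CC(C)(C)[Si](C)(C)OS(=O)(=O)C(F)(F)F
Why: Silylation of a chelated, doubly flanked phenol with the silyl triflate and a hindered base; the non-enolisable aldehyde, the aryl bromide and the chromene should be inert.

Step 4
Reactants: 7 8-bromo-5-(tert-butyldimethylsilyloxy)-2,2-dimethyl-2H-chromene-6-carbaldehyde
Product: 8 8-bromo-5-(tert-butyldimethylsilyloxy)-6-ethenyl-2,2-dimethyl-2H-chromene
Conditions: Ph3PCH3Br (1.5 equiv), KOtBu (1.4 equiv), THF, 0 °C to rt
Reagents that add atoms: methyltriphenylphosphonium bromide C[P+](c1ccccc1)(c1ccccc1)c1ccccc1.[Br-]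
Why: Wittig methylenation of a non-enolisable aryl aldehyde; the slight deficit of base leaves no free alkoxide to attack the aryl silyl ether.

Step 5
Reactants: 8 8-bromo-5-(tert-butyldimethylsilyloxy)-6-ethenyl-2,2-dimethyl-2H-chromene; 9 1-bromo-3-methylbut-2-ene
Product: 12 5-(tert-butyldimethylsilyloxy)-6-ethenyl-2,2-dimethyl-8-(3-methylbut-2-enyl)-2H-chromene, via aryllithium 10 (not isolated), via arylcopper 11 (not isolated)
Conditions: n-BuLi (1.05 equiv), THF, −78 °C; CuBr·SMe2 (1.0 equiv), −78 to −40 °C; 9 (1.5 equiv), −40 to 0 °C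
Reagents that add atoms: none
Why: Bromine–lithium exchange (faster at −78 °C than addition of n-BuLi to the electron-rich vinyl group, as with other bromostyrenes), transmetalation to copper and SN2 allylation at the primary carbon of 9 should place a linear prenyl group exactly at C8, a position para to the silyloxy group that phenoxide C-alkylation would not reach.

Step 6
Reactants: 2 2-hydroxy-4,6-bis(tert-butyldimethylsilyloxy)benzaldehyde; 12 5-(tert-butyldimethylsilyloxy)-6-ethenyl-2,2-dimethyl-8-(3-methylbut-2-enyl)-2H-chromene; 13 trimethyl orthoformate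
Product: 16 (2S,4S)-5,7-bis(tert-butyldimethylsilyloxy)-2-[5-(tert-butyldimethylsilyloxy)-2,2-dimethyl-8-(3-methylbut-2-enyl)-2H-chromen-6-yl]-4-methoxychromane (2,4-cis), via dimethyl acetal 14 (not isolated), via 4-methoxy ortho-quinone methide 15 (not isolated)
Conditions: 2 (1.2 equiv), 13 (1.5 equiv), TRIP (3,3'-bis(2,4,6-triisopropylphenyl)-1,1'-binaphthyl-2,2'-diyl hydrogen phosphate, 10 mol %; enantiomer chosen for the 2S configuration of 16), 5 Å MS, PhMe, rt; then 12 (1.0 equiv), −30 °C
Reagents that add atoms: none
Why: Proposed new method: the acid first exchanges the formyl group of 2 with 13 to acetal 14, which loses methanol to the 4-methoxy ortho-quinone methide 15, held protonated or hydrogen bonded in a contact ion pair with the chiral phosphate; the terminal CH2 of the vinyl group of 12 then adds to the methide carbon (C3–C4) and the ring A oxygen captures the benzylic carbon (O1–C2) in an inverse-demand oxa-[4+2] that is probably concerted but asynchronous. The closest known reactions are the acid-catalysed three-component chroman synthesis from salicylaldehydes, orthoformates and styrenes (racemic 2-aryl-4-alkoxychromans) and chiral phosphoric acid controlled cycloadditions of ortho-quinone methides with electron-rich alkenes. Ring C closes as a six-membered ring in the [4+2] mode, or in the stepwise limit by 6-endo-trig attack of the phenol oxygen on the para-alkoxybenzyl cation while the phosphate is still bound to that phenol. C2 is set by the catalyst, whose 2,4,6-triisopropylphenyl walls should leave one face of the vinyl arene open inside the ion pair, and C4 follows from an endo approach (aryl and methoxy cis); only C2 matters, since C4 becomes the carbonyl carbon and a trans epimer sharing 2S would converge. The step needs the vinyl group to react in preference to the chromene and prenyl double bonds: it is the only terminal alkene and is conjugated with the para ring oxygen, whereas the chromene alkene must be attacked next to its quaternary carbon and the prenyl alkene gives no benzylic cation. The phenol beside the vinyl group is kept silylated so that it cannot trap C4 of the product as a bridged ether, and the weak acid and low temperature are chosen to spare the styrene and the aryl silyl ethers.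

Step 7
Reactants: 16 (2S,4S)-4-methoxychromane tris-TBS ether
Product: 17 (2S)-5,7-bis(tert-butyldimethylsilyloxy)-2-[5-(tert-butyldimethylsilyloxy)-2,2-dimethyl-8-(3-methylbut-2-enyl)-2H-chromen-6-yl]chroman-4-ol (mixture of C4 epimers)
Conditions: PPTS (pyridinium p-toluenesulfonate, 20 mol %), acetone/H2O 4:1, rt
Reagents that add atoms: water O
Why: SN1 solvolysis of the benzylic methyl ether: mild acid ionises C4–OMe to a cation stabilised by the three ring A oxygens and water in large excess captures it, while C2 is not involved and the C4 epimer mixture is of no consequence.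

Step 8
Reactants: 17 (2S)-chroman-4-ol tris-TBS ether
Product: 18 (2S)-5,7-bis(tert-butyldimethylsilyloxy)-2-[5-(tert-butyldimethylsilyloxy)-2,2-dimethyl-8-(3-methylbut-2-enyl)-2H-chromen-6-yl]chroman-4-one
Conditions: DMP (Dess–Martin periodinane, 1.3 equiv), NaHCO3 (3 equiv), CH2Cl2, 0 °C to rt
Reagents that add atoms: none
Why: Dess–Martin oxidation of a secondary benzylic alcohol under bicarbonate buffer; both C4 epimers converge on the ketone, and the alkenes and silyl ethers should be untouched.

Step 9
Reactants: 18 (2S)-chroman-4-one tris-TBS ether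
Product: 19 (2S)-5,7-dihydroxy-2-[5-hydroxy-2,2-dimethyl-8-(3-methylbut-2-enyl)-2H-chromen-6-yl]chroman-4-one
Conditions: TBAF (Bu4NF, 3.3 equiv), AcOH (4 equiv), THF, 0 °C
Reagents that add atoms: none
Why: Fluoride cleavage of the three aryl silyl ethers; acetic acid keeps the liberated phenoxides protonated, which should prevent the base-induced ring opening to the chalcone that would racemise C2.

**Compound list**

1 | 2,4,6-trihydroxybenzaldehyde | O=Cc1c(O)cc(O)cc1O | starting material
2 | 2-hydroxy-4,6-bis(tert-butyldimethylsilyloxy)benzaldehyde | O=Cc1c(O)cc(O[Si](C)(C)C(C)(C)C)cc1O[Si](C)(C)C(C)(C)C | intermediate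
3 | 5-bromo-2,4-dihydroxybenzaldehyde | O=Cc1cc(Br)c(O)cc1O | starting material
4 | 3-methylbut-2-enal | CC(C)=CC=O | starting material
5 | 5-bromo-2-hydroxy-3-(3-methylbut-2-enylidene)-4-oxocyclohexa-1,5-diene-1-carbaldehyde (ortho-quinone methide) | O=CC1=C(O)C(=CC=C(C)C)C(=O)C(Br)=C1 | intermediate (not isolated)
6 | 8-bromo-5-hydroxy-2,2-dimethyl-2H-chromene-6-carbaldehyde | Brc1cc(C=O)c(O)c2c1OC(C)(C)C=C2 | intermediate
7 | 8-bromo-5-(tert-butyldimethylsilyloxy)-2,2-dimethyl-2H-chromene-6-carbaldehyde | Brc1cc(C=O)c(O[Si](C)(C)C(C)(C)C)c2c1OC(C)(C)C=C2 | intermediate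
8 | 8-bromo-5-(tert-butyldimethylsilyloxy)-6-ethenyl-2,2-dimethyl-2H-chromene | Brc1cc(C=C)c(O[Si](C)(C)C(C)(C)C)c2c1OC(C)(C)C=C2 | intermediate
9 | 1-bromo-3-methylbut-2-ene | CC(C)=CCBr | starting material
10 | [5-(tert-butyldimethylsilyloxy)-6-ethenyl-2,2-dimethyl-2H-chromen-8-yl]lithium | [Li]c1cc(C=C)c(O[Si](C)(C)C(C)(C)C)c2c1OC(C)(C)C=C2 | intermediate (not isolated)
11 | [5-(tert-butyldimethylsilyloxy)-6-ethenyl-2,2-dimethyl-2H-chromen-8-yl]copper | [Cu]c1cc(C=C)c(O[Si](C)(C)C(C)(C)C)c2c1OC(C)(C)C=C2 | intermediate (not isolated)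
12 | 5-(tert-butyldimethylsilyloxy)-6-ethenyl-2,2-dimethyl-8-(3-methylbut-2-enyl)-2H-chromene | CC(C)=CCc1cc(C=C)c(O[Si](C)(C)C(C)(C)C)c2c1OC(C)(C)C=C2 | intermediate
13 | trimethyl orthoformate | COC(OC)OC | starting material
14 | 3,5-bis(tert-butyldimethylsilyloxy)-2-(dimethoxymethyl)phenol | COC(OC)c1c(O)cc(O[Si](C)(C)C(C)(C)C)cc1O[Si](C)(C)C(C)(C)C | intermediate (not isolated)
15 | 3,5-bis(tert-butyldimethylsilyloxy)-6-(methoxymethylidene)cyclohexa-2,4-dien-1-one | COC=C1C(=O)C=C(O[Si](C)(C)C(C)(C)C)C=C1O[Si](C)(C)C(C)(C)C | intermediate (not isolated)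
16 | (2S,4S)-5,7-bis(tert-butyldimethylsilyloxy)-2-[5-(tert-butyldimethylsilyloxy)-2,2-dimethyl-8-(3-methylbut-2-enyl)-2H-chromen-6-yl]-4-methoxychromane (2,4-cis) | CC(C)=CCc1cc([C@@H]2C[C@H](OC)c3c(O[Si](C)(C)C(C)(C)C)cc(O[Si](C)(C)C(C)(C)C)cc3O2)c(O[Si](C)(C)C(C)(C)C)c2c1OC(C)(C)C=C2 | intermediate
17 | (2S)-5,7-bis(tert-butyldimethylsilyloxy)-2-[5-(tert-butyldimethylsilyloxy)-2,2-dimethyl-8-(3-methylbut-2-enyl)-2H-chromen-6-yl]chroman-4-ol (C4 epimers) | CC(C)=CCc1cc([C@@H]2CC(O)c3c(O[Si](C)(C)C(C)(C)C)cc(O[Si](C)(C)C(C)(C)C)cc3O2)c(O[Si](C)(C)C(C)(C)C)c2c1OC(C)(C)C=C2 | intermediate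
18 | (2S)-5,7-bis(tert-butyldimethylsilyloxy)-2-[5-(tert-butyldimethylsilyloxy)-2,2-dimethyl-8-(3-methylbut-2-enyl)-2H-chromen-6-yl]chroman-4-one | CC(C)=CCc1cc([C@@H]2CC(=O)c3c(O[Si](C)(C)C(C)(C)C)cc(O[Si](C)(C)C(C)(C)C)cc3O2)c(O[Si](C)(C)C(C)(C)C)c2c1OC(C)(C)C=C2 | intermediate
19 | (2S)-5,7-dihydroxy-2-[5-hydroxy-2,2-dimethyl-8-(3-methylbut-2-enyl)-2H-chromen-6-yl]chroman-4-one | CC(C)=CCc1cc([C@@H]2CC(=O)c3c(O)cc(O)cc3O2)c(O)c2c1OC(C)(C)C=C2 | target

**Step count and risks**

Total steps: 9. Longest linear sequence: 8 steps (steps 2, 3, 4, 5, 6, 7, 8, 9).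

Steps most likely to fail:

1. Step 6. The ion pair may give poor facial selectivity at C2, because the silylated styrene offers the catalyst no hydrogen-bond handle. The acid may also oligomerise the electron-rich styrene before the quinone methide is intercepted. The fallback uses known chemistry and sets out from 2, 12 and 13. Sc(OTf)3 (5 mol %) in CH2Cl2 at 0 °C, the established racemic three-component chroman synthesis, should give the racemic 2,4-cis-4-methoxychromane tris-TBS ether F1. Hydrolysis as in step 7 should give the racemic chroman-4-ol F2, and Dess–Martin oxidation as in step 8 the racemic tris-TBS chroman-4-one F3. Kinetic resolution by Noyori–Ikariya asymmetric transfer hydrogenation follows (RuCl(p-cymene)[(R,R)-TsDPEN] or its mirror image, whichever reduces the 2R ketone faster, HCO2H/Et3N, EtOAc, rt), stopped near half conversion. It should convert the 2R enantiomer into the (2R,4R)-cis-chroman-4-ol F4 and leave the 2S ketone, which is separated by chromatography; the route is rejoined at 18.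

2. Step 5. The butyllithium or the aryllithium may add to the vinyl group (anionic oligomerisation) in competition with halogen–lithium exchange, or the allylation may go partly through SN2' attack to a reverse-prenyl group. The fallback sets out from 7, before the vinyl group exists. Stille coupling with tributyl(3-methylbut-2-enyl)stannane (Pd(PPh3)4, DMF, 90 °C) should give 5-(tert-butyldimethylsilyloxy)-2,2-dimethyl-8-(3-methylbut-2-enyl)-2H-chromene-6-carbaldehyde F5. Wittig methylenation as in step 4 then returns to the route at 12.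

3. Step 7. The C4 cation may lose a C3 proton faster than water captures it (elimination to the flav-3-ene), or prolonged acid may ionise O1–C2 and erode C2. The fallback sets out from 16 and avoids the solvolysis altogether. DDQ (1.1 equiv) in CH2Cl2/pH 7 buffer at 0 °C should abstract hydride from C4–H, the most electron-rich benzylic ether C–H in the molecule; water addition and loss of methanol then give the ketone directly. The route is rejoined at 18, and no new compound is made (F0).

**Further compounds**

F1 | step 6 | racemic 2,4-cis-5,7-bis(tert-butyldimethylsilyloxy)-2-[5-(tert-butyldimethylsilyloxy)-2,2-dimethyl-8-(3-methylbut-2-enyl)-2H-chromen-6-yl]-4-methoxychromane | CC(C)=CCc1cc(C2CC(OC)c3c(O[Si](C)(C)C(C)(C)C)cc(O[Si](C)(C)C(C)(C)C)cc3O2)c(O[Si](C)(C)C(C)(C)C)c2c1OC(C)(C)C=C2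
F2 | step 6 | racemic 5,7-bis(tert-butyldimethylsilyloxy)-2-[5-(tert-butyldimethylsilyloxy)-2,2-dimethyl-8-(3-methylbut-2-enyl)-2H-chromen-6-yl]chroman-4-ol | CC(C)=CCc1cc(C2CC(O)c3c(O[Si](C)(C)C(C)(C)C)cc(O[Si](C)(C)C(C)(C)C)cc3O2)c(O[Si](C)(C)C(C)(C)C)c2c1OC(C)(C)C=C2
F3 | step 6 | racemic 5,7-bis(tert-butyldimethylsilyloxy)-2-[5-(tert-butyldimethylsilyloxy)-2,2-dimethyl-8-(3-methylbut-2-enyl)-2H-chromen-6-yl]chroman-4-one | CC(C)=CCc1cc(C2CC(=O)c3c(O[Si](C)(C)C(C)(C)C)cc(O[Si](C)(C)C(C)(C)C)cc3O2)c(O[Si](C)(C)C(C)(C)C)c2c1OC(C)(C)C=C2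
F4 | step 6 | (2R,4R)-5,7-bis(tert-butyldimethylsilyloxy)-2-[5-(tert-butyldimethylsilyloxy)-2,2-dimethyl-8-(3-methylbut-2-enyl)-2H-chromen-6-yl]chroman-4-ol (2,4-cis) | CC(C)=CCc1cc([C@H]2C[C@@H](O)c3c(O[Si](C)(C)C(C)(C)C)cc(O[Si](C)(C)C(C)(C)C)cc3O2)c(O[Si](C)(C)C(C)(C)C)c2c1OC(C)(C)C=C2
F5 | step 5 | 5-(tert-butyldimethylsilyloxy)-2,2-dimethyl-8-(3-methylbut-2-enyl)-2H-chromene-6-carbaldehyde | CC(C)=CCc1cc(C=O)c(O[Si](C)(C)C(C)(C)C)c2c1OC(C)(C)C=C2
F0 | step 7 | none | none
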